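At early times the flask holds D but no dissolved X, which the gas Z has to deliver.

    D + X → E + G (k1 = 0.016 /M/s)
    X + E ⇌ X.E, settled at all times (K2 = 52000 /M)
    Z ⇌ X, rate k3*(csat - [X]) (k3 = 0.0070 /s, csat = 69 mM)
    G → L (k4 = 3.8 × 10⁻⁴ /s)

D 0.50 M; Z 69 mM (held); time 80 min

- part of the D that has reacted at 80 min
- share of the unused X that is free and not bound as X.E, at 80 min

One number carries this flask: the demand number n, twice 0.016 /M/s times [D] over 0.0070 /s, which at the charge is 2.29. The first rung is the binding, kept at balance: with free X near 21.0 mM, [X.E]/[E] is 1090, so nearly all E is bound and each D reacted costs two X. Next come the half-life of X against D as charged, 1.4 min, and that of the transfer, 1.65 min. At the charge, slowest is D, with a half-life of 34.4 min at that free level, longer than these and than the 30 min of G. So, past the first minutes, free X sits in a quasi-steady state, [X] = 69 mM/(1 + n). The turning of G into L leaves the reacted part of D unchanged.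

Counting delivered X as reacted, bound or free makes a budget: 0.016 /M/s times 69 mM times 80 min gives 5.30. It is spent on the logarithm of the fall in [D], the fall in n, and [X] times 0.016 /M/s over 0.0070 /s. A first pass, taking [D] small and [X] at 69 mM, gives 0.0288 M. A second, with [X] at 61.0 mM, gives 0.0248 M. We commit to 95.0% of D reacted, and, taking X.E as the D reacted, to [X] of 62.0 mM and a free share of the unused X of 11.5%.

The forecast gives 95% (93.5% to 96.5%) and, slightly below our share, 11.4% (10.3% to 12.5%), holding that “free X tracks a quasi-steady level”. The simulation gives 95.0% and 11.4%, with [X] at 0.0610 M.

In the neighbouring flask with 2.0 M of D, same gas and time, n at the charge is 9.14, larger than here, while the budget stays 5.30. If half of D is gone, [X] reckons to 12.4 mM and the spending comes to 5.29, about the budget, with a free share of 1.22%. That flask gives 50.1% of D reacted, [X] of 0.0124 M and a free share of 1.22%.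

The numbers were drawn at random within sensible limits.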